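**Retrosynthetic overview**
- Last operations: removal of the O-methyl and O-silyl groups; before that, the C1–acyl bond is made by bridgehead lithiation of the vinylogous methyl ester and acylation with (R)-2-methylbutanoyl chloride.
- Key disconnection: bonds C1–C2 and C4–C5 of ring C1–C2–C3–C4–C5–C9, i.e. both bridges of the bicyclo[3.3.1] core at once. This gives a monocyclic silyl enol ether and a 2-alkylmalonyl dichloride that already carries the whole C3 side chain (Effenberger-type α,α′-annulation).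
- Enabling feature: the C9 ketone lies between two enolisable carbons, C1 and C5 (a 1,3-bis-nucleophile held in ring C1–C8–C7–C6–C5–C9), and C2–C3–C4 is a malonyl unit (a 1,3-bis-electrophile). The C7 prenyl stereocentre steers both bridgeheads.
- Ring order: ring C1–C8–C7–C6–C5–C9 first (asymmetric Michael addition/aldol condensation sets C7; the C5 prenyl and C8 gem-dimethyl groups are added on the enone), ring C1–C2–C3–C4–C5–C9 last.

Key step: step 12

Assumption: 5-methylhex-4-enal and (R)-2-methylbutanoic acid are bought; the ring carbon that becomes C5 is carried as an epimer mixture (left undefined in the SMILES) because it is planarised in the key step.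

Step 1
Reactants: 1 5-methylhex-4-enal; 2 but-3-en-2-one
Product: 3 (2S)-2-(3-methylbut-2-en-1-yl)-5-oxohexanal
Conditions: (S)-2-[methoxy(diphenyl)methyl]pyrrolidine (5 mol%), ethyl 3,4-dihydroxybenzoate (20 mol%), neat, 4 °C
Reagents that add atoms: none
Why: Enamine-catalysed asymmetric Michael addition of the aldehyde to the enone; the diarylprolinol ether shields one face of the E-enamine, so the enone should add to the open face and set the α-centre (the future C7) as S.

Step 2
Reactants: 3 (2S)-2-(3-methylbut-2-en-1-yl)-5-oxohexanal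
Product: 4 (4S)-4-(3-methylbut-2-en-1-yl)cyclohex-2-en-1-one
Conditions: 0.1 M aq. KOH, n-Bu4NOH (cat.), Et2O–THF, reflux
Reagents that add atoms: none
Why: Intramolecular aldol condensation (methyl-ketone enolate onto the aldehyde, then dehydration) closes ring C1–C8–C7–C6–C5–C9; the mild two-phase base should consume the aldehyde faster than its α-centre enolises, and no new stereocentre is formed.

Step 3
Reactants: 4 (4S)-4-(3-methylbut-2-en-1-yl)cyclohex-2-en-1-one; 5 1-bromo-3-methylbut-2-ene
Product: 7 (4R)-4,6-bis(3-methylbut-2-en-1-yl)cyclohex-2-en-1-one (C-6 epimers), via lithium dienolate 6 (not isolated)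
Conditions: LDA, THF, −78 °C; then 5, −78 → 0 °C
Reagents that add atoms: none
Why: Kinetic α′-deprotonation gives the cross-conjugated dienolate, which is C-alkylated by the allylic bromide (enolate alkylation); the new C-6 centre may form as either epimer because it becomes sp2 in step 12, and the C-4 centre is untouched (its descriptor changes only through CIP priorities).

Step 4
Reactants: 7 (4R)-4,6-bis(3-methylbut-2-en-1-yl)cyclohex-2-en-1-one (C-6 epimers)
Product: 8 {[(4R)-3-methyl-4,6-bis(3-methylbut-2-en-1-yl)cyclohex-1-en-1-yl]oxy}trimethylsilane (C-3 and C-6 epimers)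
Conditions: MeMgBr, CuBr·SMe2 (cat.), TMSCl, HMPA, THF, −78 °C
Reagents that add atoms: methylmagnesium bromide C[Mg]Br; chlorotrimethylsilane C[Si](C)(C)Cl
Why: Copper-catalysed conjugate addition of the methyl Grignard reagent with in situ O-silylation of the enolate gives the regiodefined silyl enol ether; the C-3 centre it creates is erased in step 5.

Step 5
Reactants: 8 {[(4R)-3-methyl-4,6-bis(3-methylbut-2-en-1-yl)cyclohex-1-en-1-yl]oxy}trimethylsilane
Product: 9 (4R)-3-methyl-4,6-bis(3-methylbut-2-en-1-yl)cyclohex-2-en-1-one (C-6 epimers)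
Conditions: Pd(OAc)2 (cat.), O2 (1 atm), DMSO, rt
Reagents that add atoms: none
Why: Saegusa–Ito oxidation: the Pd(II) enolate from the silyl enol ether undergoes β-hydride elimination toward C-3 and returns the enone with its β-methyl group; no stereocentre is formed and the γ-centre is not enolised under these neutral conditions.

Step 6
Reactants: 9 (4R)-3-methyl-4,6-bis(3-methylbut-2-en-1-yl)cyclohex-2-en-1-one
Product: 10 {[(4R)-3,3-dimethyl-4,6-bis(3-methylbut-2-en-1-yl)cyclohex-1-en-1-yl]oxy}trimethylsilane (C-6 epimers)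
Conditions: MeMgBr, CuBr·SMe2 (cat.), TMSCl, HMPA, THF, −78 → −40 °C; Et3N quench
Reagents that add atoms: methylmagnesium bromide C[Mg]Br; chlorotrimethylsilane C[Si](C)(C)Cl
Why: A second copper-catalysed conjugate methylation with silyl trapping builds the achiral gem-dimethyl carbon (future C8) and delivers the silyl enol ether regiospecifically toward the neopentyl α-carbon (future C1).

Step 7
Reactants: 11 3-methylbutane-1,3-diol
Product: 12 3-hydroxy-3-methylbutyl 4-methylbenzenesulfonate
Conditions: TsCl, pyridine, CH2Cl2, 0 °C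
Reagents that add atoms: 4-toluenesulfonyl chloride Cc1ccc(cc1)S(Cl)(=O)=O
Why: Sulfonylation should be selective for the primary over the tertiary hydroxyl on steric grounds; no stereocentre is involved.

Step 8
Reactants: 12 3-hydroxy-3-methylbutyl 4-methylbenzenesulfonate
Product: 13 3-[(tert-butyldimethylsilyl)oxy]-3-methylbutyl 4-methylbenzenesulfonate
Conditions: TBSOTf, 2,6-lutidine, CH2Cl2, 0 °C → rt
Reagents that add atoms: tert-butyldimethylsilyl triflate CC(C)(C)[Si](C)(C)OS(=O)(=O)C(F)(F)F
Why: Silylation of the tertiary alcohol with the reactive silyl triflate gives an ether that is robust to acid chlorides, amide bases and hot chloride.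

Step 9
Reactants: 13 3-[(tert-butyldimethylsilyl)oxy]-3-methylbutyl 4-methylbenzenesulfonate; 14 dibenzyl malonate
Product: 16 dibenzyl 2-{3-[(tert-butyldimethylsilyl)oxy]-3-methylbutyl}malonate, via sodium malonate enolate 15 (not isolated)
Conditions: NaH, DMF, 0 °C; then 13, 60 °C (14 in excess)
Reagents that add atoms: none
Why: Malonic ester alkylation (SN2 at the primary sulfonate); excess malonate suppresses dialkylation.

Step 10
Reactants: 16 dibenzyl 2-{3-[(tert-butyldimethylsilyl)oxy]-3-methylbutyl}malonate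
Product: 17 2-{3-[(tert-butyldimethylsilyl)oxy]-3-methylbutyl}malonic acid
Conditions: H2 (1 atm), Pd/C, EtOAc, rt
Reagents that add atoms: none
Why: Hydrogenolysis of the benzyl esters frees the diacid under neutral conditions, without heat (no decarboxylation) and with no alkene present at this stage.

Step 11
Reactants: 17 2-{3-[(tert-butyldimethylsilyl)oxy]-3-methylbutyl}malonic acid
Product: 18 2-{3-[(tert-butyldimethylsilyl)oxy]-3-methylbutyl}malonyl dichloride
Conditions: 1-chloro-N,N,2-trimethylprop-1-en-1-amine (2.2 equiv), CH2Cl2, 0 °C → rt; used crude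
Reagents that add atoms: 1-chloro-N,N,2-trimethylprop-1-en-1-amine CC(C)=C(Cl)N(C)C
Why: The α-chloroenamine converts carboxylic acids into acid chlorides under neutral conditions, so no HCl is evolved and the tertiary silyl ether should survive.

Step 12
Reactants: 10 {[(4R)-3,3-dimethyl-4,6-bis(3-methylbut-2-en-1-yl)cyclohex-1-en-1-yl]oxy}trimethylsilane; 18 2-{3-[(tert-butyldimethylsilyl)oxy]-3-methylbutyl}malonyl dichloride
Product: 20 (1R,5S,7R)-3-{3-[(tert-butyldimethylsilyl)oxy]-3-methylbutyl}-4-hydroxy-8,8-dimethyl-5,7-bis(3-methylbut-2-en-1-yl)bicyclo[3.3.1]non-3-ene-2,9-dione, via β-keto acid chloride 19 (not isolated)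
Conditions: Et2O, −20 °C → rt; then aq. KOH, BnEt3NCl, rt; then cold dilute HCl to pH 3
Reagents that add atoms: none
Why: The enol ether carbon C-1 is acylated by one COCl group of 18 (loss of TMSCl) to give the 2-acylcyclohexanone 19, whose ketone re-enolises toward C-5 under the HCl formed and is C-acylated intramolecularly by the second COCl group, after which the new 1,3-diketone tautomerises to the C-3 enol. The closest known reaction is the Effenberger α,α′-annulation of cyclohexanone enol ethers with malonyl dichloride, run here with a 2-alkylmalonyl dichloride so that the C-3 chain arrives in the same operation. Ring C1–C2–C3–C4–C5–C9 closes in a 6-(enolendo)-exo-trig acyl substitution (enol carbon C-5 onto the C-4 acyl chloride), which is possible only when the C-1 chain and the attack at C-5 are both axial, so C-1 and C-5 form cis by ring constraint. Their configuration relative to C-7 is controlled by the existing C-7 stereocentre: C-1 of 19 epimerises through its β-diketone enol and C-5 is planar in the enol, so closure should go through the chair that keeps the C-7 prenyl group equatorial (exo) and away from the forming bridge, giving (1R,5S,7R). The step needs C- over O-acylation at C-5 and survival of the prenyl alkenes and the silyl ether: O-acyl enol lactones are saponified in the KOH/phase-transfer work-up while the trione is held as its enolate, ethereal HCl at or below rt should neither add to trisubstituted alkenes nor ionise the silyl ether, and both C-6 epimers of 10 converge because that carbon is planarised.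

Step 13
Reactants: 20 (1R,5S,7R)-3-{3-[(tert-butyldimethylsilyl)oxy]-3-methylbutyl}-4-hydroxy-8,8-dimethyl-5,7-bis(3-methylbut-2-en-1-yl)bicyclo[3.3.1]non-3-ene-2,9-dione
Product: 21 (1R,5S,7R)-3-{3-[(tert-butyldimethylsilyl)oxy]-3-methylbutyl}-4-methoxy-8,8-dimethyl-5,7-bis(3-methylbut-2-en-1-yl)bicyclo[3.3.1]non-3-ene-2,9-dione
Conditions: TMSCHN2, MeOH–toluene, 0 °C; separation of the enol ether regioisomers
Reagents that add atoms: (trimethylsilyl)diazomethane C[Si](C)(C)C=[N+]=[N-]
Why: O-Methylation of the vinylogous acid by diazomethane released in situ should give both enol ethers; 21, whose C1–H lies between the C2 and C9 carbonyls, is separated for step 15, while the 2-O-methyl isomer is returned to 20 by LiCl/DMSO; no stereocentre is formed.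

Step 14
Reactants: 22 (2R)-2-methylbutanoic acid
Product: 23 (2R)-2-methylbutanoyl chloride
Conditions: (COCl)2, DMF (cat.), CH2Cl2, 0 °C → rt; distilled
Reagents that add atoms: oxalyl chloride O=C(Cl)C(Cl)=O
Why: Acid chloride formation through the Vilsmeier-type chloroiminium intermediate proceeds without base, so the α-stereocentre should be retained.

Step 15
Reactants: 21 (1R,5S,7R)-3-{3-[(tert-butyldimethylsilyl)oxy]-3-methylbutyl}-4-methoxy-8,8-dimethyl-5,7-bis(3-methylbut-2-en-1-yl)bicyclo[3.3.1]non-3-ene-2,9-dione; 23 (2R)-2-methylbutanoyl chloride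
Product: 25 (1S,5S,7R)-3-{3-[(tert-butyldimethylsilyl)oxy]-3-methylbutyl}-4-methoxy-8,8-dimethyl-1-[(2R)-2-methylbutanoyl]-5,7-bis(3-methylbut-2-en-1-yl)bicyclo[3.3.1]non-3-ene-2,9-dione, via bridgehead organolithium 24 (not isolated)
Conditions: LiTMP (1.2 equiv), THF, −78 °C; then 23, −78 °C; AcOH quench
Reagents that add atoms: none
Why: Bridgehead lithiation–acylation, the established way to place the C1 acyl group on vinylogous esters of this bicyclic class: LiTMP removes the only bridgehead hydrogen (C3 is fully substituted, so no vinylic deprotonation competes), the configurationally fixed organolithium is acylated with retention at C1, and the (R)-α-centre is brought in intact with 23, the near-stoichiometric base and low temperature limiting ketene formation.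

Step 16
Reactants: 25 (1S,5S,7R)-3-{3-[(tert-butyldimethylsilyl)oxy]-3-methylbutyl}-4-methoxy-8,8-dimethyl-1-[(2R)-2-methylbutanoyl]-5,7-bis(3-methylbut-2-en-1-yl)bicyclo[3.3.1]non-3-ene-2,9-dione
Product: 26 (1S,5S,7R)-3-{3-[(tert-butyldimethylsilyl)oxy]-3-methylbutyl}-4-hydroxy-8,8-dimethyl-1-[(2R)-2-methylbutanoyl]-5,7-bis(3-methylbut-2-en-1-yl)bicyclo[3.3.1]non-3-ene-2,9-dione
Conditions: LiCl, DMSO, 120 °C; dilute HCl work-up
Reagents that add atoms: none
Why: Krapcho-type SN2 demethylation of the vinylogous methyl ester by chloride is non-basic, so the acyl α-centre should not epimerise and the silyl ether and alkenes are untouched.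

Step 17
Reactants: 26 (1S,5S,7R)-3-{3-[(tert-butyldimethylsilyl)oxy]-3-methylbutyl}-4-hydroxy-8,8-dimethyl-1-[(2R)-2-methylbutanoyl]-5,7-bis(3-methylbut-2-en-1-yl)bicyclo[3.3.1]non-3-ene-2,9-dione
Product: 27 (1S,5S,7R)-4-hydroxy-3-(3-hydroxy-3-methylbutyl)-8,8-dimethyl-1-[(2R)-2-methylbutanoyl]-5,7-bis(3-methylbut-2-en-1-yl)bicyclo[3.3.1]non-3-ene-2,9-dione
Conditions: TBAF, THF, 50 °C; aq. NH4Cl
Reagents that add atoms: none
Why: Fluoride-mediated desilylation frees the tertiary alcohol while the enol is present as its unreactive enolate, so the alkoxide cannot add to C2 or C4 (the reason demethylation precedes desilylation); no stereocentre is affected.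

**Compound list**
1 | 5-methylhex-4-enal | CC(C)=CCCC=O | starting material
2 | but-3-en-2-one | CC(=O)C=C | starting material
3 | (2S)-2-(3-methylbut-2-en-1-yl)-5-oxohexanal | CC(=O)CC[C@@H](CC=C(C)C)C=O | intermediate
4 | (4S)-4-(3-methylbut-2-en-1-yl)cyclohex-2-en-1-one | O=C1CC[C@@H](CC=C(C)C)C=C1 | intermediate
5 | 1-bromo-3-methylbut-2-ene | CC(C)=CCBr | starting material
6 | lithium cross-conjugated dienolate of 4 (O-lithio, C-4 unchanged) | [Li]OC1=CC[C@@H](CC=C(C)C)C=C1 | intermediate
7 | (4R)-4,6-bis(3-methylbut-2-en-1-yl)cyclohex-2-en-1-one (C-6 epimers; C-4 geometry as in 4) | O=C1C(CC=C(C)C)C[C@@H](CC=C(C)C)C=C1 | intermediate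
8 | {[(4R)-3-methyl-4,6-bis(3-methylbut-2-en-1-yl)cyclohex-1-en-1-yl]oxy}trimethylsilane (C-3 and C-6 epimers) | C[Si](C)(C)OC1=CC(C)[C@H](CC=C(C)C)CC1CC=C(C)C | intermediate
9 | (4R)-3-methyl-4,6-bis(3-methylbut-2-en-1-yl)cyclohex-2-en-1-one (C-6 epimers) | O=C1C=C(C)[C@H](CC=C(C)C)CC1CC=C(C)C | intermediate
10 | {[(4R)-3,3-dimethyl-4,6-bis(3-methylbut-2-en-1-yl)cyclohex-1-en-1-yl]oxy}trimethylsilane (C-6 epimers) | C[Si](C)(C)OC1=CC(C)(C)[C@H](CC=C(C)C)CC1CC=C(C)C | intermediate
11 | 3-methylbutane-1,3-diol | CC(C)(O)CCO | starting material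
12 | 3-hydroxy-3-methylbutyl 4-methylbenzenesulfonate | CC(C)(O)CCOS(=O)(=O)c1ccc(C)cc1 | intermediate
13 | 3-[(tert-butyldimethylsilyl)oxy]-3-methylbutyl 4-methylbenzenesulfonate | CC(C)(CCOS(=O)(=O)c1ccc(C)cc1)O[Si](C)(C)C(C)(C)C | intermediate
14 | dibenzyl malonate | O=C(CC(=O)OCc1ccccc1)OCc1ccccc1 | starting material
15 | sodium enolate of dibenzyl malonate | [Na+].[O-]C(OCc1ccccc1)=CC(=O)OCc1ccccc1 | intermediate
16 | dibenzyl 2-{3-[(tert-butyldimethylsilyl)oxy]-3-methylbutyl}malonate | CC(C)(CCC(C(=O)OCc1ccccc1)C(=O)OCc1ccccc1)O[Si](C)(C)C(C)(C)C | intermediate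
17 | 2-{3-[(tert-butyldimethylsilyl)oxy]-3-methylbutyl}malonic acid | CC(C)(CCC(C(=O)O)C(=O)O)O[Si](C)(C)C(C)(C)C | intermediate
18 | 2-{3-[(tert-butyldimethylsilyl)oxy]-3-methylbutyl}malonyl dichloride | CC(C)(CCC(C(Cl)=O)C(Cl)=O)O[Si](C)(C)C(C)(C)C | intermediate
19 | 2-{3-[(tert-butyldimethylsilyl)oxy]-3-methylbutyl}-3-[(5R)-6,6-dimethyl-3,5-bis(3-methylbut-2-en-1-yl)-2-oxocyclohexyl]-3-oxopropanoyl chloride (other centres undefined) | O=C1C(CC=C(C)C)C[C@@H](CC=C(C)C)C(C)(C)C1C(=O)C(CCC(C)(C)O[Si](C)(C)C(C)(C)C)C(Cl)=O | intermediate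
20 | (1R,5S,7R)-3-{3-[(tert-butyldimethylsilyl)oxy]-3-methylbutyl}-4-hydroxy-8,8-dimethyl-5,7-bis(3-methylbut-2-en-1-yl)bicyclo[3.3.1]non-3-ene-2,9-dione | O=C1C(CCC(C)(C)O[Si](C)(C)C(C)(C)C)=C(O)[C@]2(CC=C(C)C)C[C@@H](CC=C(C)C)C(C)(C)[C@H]1C2=O | intermediate
21 | (1R,5S,7R)-3-{3-[(tert-butyldimethylsilyl)oxy]-3-methylbutyl}-4-methoxy-8,8-dimethyl-5,7-bis(3-methylbut-2-en-1-yl)bicyclo[3.3.1]non-3-ene-2,9-dione | O=C1C(CCC(C)(C)O[Si](C)(C)C(C)(C)C)=C(OC)[C@]2(CC=C(C)C)C[C@@H](CC=C(C)C)C(C)(C)[C@H]1C2=O | intermediate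
22 | (2R)-2-methylbutanoic acid | CC[C@@H](C)C(=O)O | starting material
23 | (2R)-2-methylbutanoyl chloride | CC[C@@H](C)C(Cl)=O | intermediate
24 | C-1 bridgehead lithio derivative of 21 | [Li][C@]12C(=O)C(CCC(C)(C)O[Si](C)(C)C(C)(C)C)=C(OC)[C@](CC=C(C)C)(C[C@@H](CC=C(C)C)C1(C)C)C2=O | intermediate
25 | (1S,5S,7R)-3-{3-[(tert-butyldimethylsilyl)oxy]-3-methylbutyl}-4-methoxy-8,8-dimethyl-1-[(2R)-2-methylbutanoyl]-5,7-bis(3-methylbut-2-en-1-yl)bicyclo[3.3.1]non-3-ene-2,9-dione | CC[C@@H](C)C(=O)[C@]12C(=O)C(CCC(C)(C)O[Si](C)(C)C(C)(C)C)=C(OC)[C@](CC=C(C)C)(C[C@@H](CC=C(C)C)C1(C)C)C2=O | intermediate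
26 | (1S,5S,7R)-3-{3-[(tert-butyldimethylsilyl)oxy]-3-methylbutyl}-4-hydroxy-8,8-dimethyl-1-[(2R)-2-methylbutanoyl]-5,7-bis(3-methylbut-2-en-1-yl)bicyclo[3.3.1]non-3-ene-2,9-dione | CC[C@@H](C)C(=O)[C@]12C(=O)C(CCC(C)(C)O[Si](C)(C)C(C)(C)C)=C(O)[C@](CC=C(C)C)(C[C@@H](CC=C(C)C)C1(C)C)C2=O | intermediate
27 | (1S,5S,7R)-4-hydroxy-3-(3-hydroxy-3-methylbutyl)-8,8-dimethyl-1-[(2R)-2-methylbutanoyl]-5,7-bis(3-methylbut-2-en-1-yl)bicyclo[3.3.1]non-3-ene-2,9-dione | CC[C@@H](C)C(=O)[C@]12C(=O)C(CCC(C)(C)O)=C(O)[C@](CC=C(C)C)(C[C@@H](CC=C(C)C)C1(C)C)C2=O | target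

**Step count and risks**

Total steps: 17. Longest linear sequence: 11 steps (1–6, 12, 13, 15, 16, 17).

Steps most likely to fail:

1. Step 12 (key annulation). The ring-closing C-acylation at the fully substituted C5 by an α-branched acyl chloride may be slow. O-Acylation to the enol lactone, ketene-type side reactions of the alkylmalonyl chloride, or acid-induced loss of the tertiary silyl ether could then take over. The fallback sets out from 10 and returns at 20. Annulation of 10 with the parent malonyl dichloride (Et2O, −20 °C → rt; KOH, BnEt3NCl) should give the C-3-unsubstituted trione F1. Conjugate addition of this cyclic 1,3-dione to but-3-en-2-one 2 (Et3N, THF) gives the 3-(3-oxobutyl) trione F2. Excess MeMgBr (THF, −78 → 0 °C; the dione is protected as its magnesium enolate and the C9 ketone is shielded) gives the hydroxy trione F3. TBSOTf/2,6-lutidine gives the bis-silyl compound F4, and K2CO3/MeOH cleaves only the labile enol silyl ether to give 20.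

2. Step 15 (bridgehead acylation). Deprotonation next to the gem-dimethyl carbon may be incomplete, and residual amide base may turn the acid chloride into its ketene, leading to O-acylation and epimerisation of the α-methyl centre. The fallback sets out from 21 and returns at 25. LiTMP followed by I2 gives the bridgehead iodide F5 (a small, fast electrophile). Iodine–magnesium exchange with i-PrMgCl·LiCl (THF, −78 °C) gives the bridgehead Grignard reagent F6, free of amide base. Addition to (2R)-2-methylbutanal F7 (from 23 with LiAlH(Ot-Bu)3, −78 °C, used at once) gives the carbinol F8 as a carbinol epimer mixture, and Dess–Martin oxidation gives 25.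

3. Step 13 (enol ether formation). Regioselectivity may be poor, with methylation going mainly to the less hindered O-2, so that little 21 is obtained. The fallback sets out from 20 and returns at 27. It turns the preference for O-2 into an advantage: SEMCl/i-Pr2NEt (CH2Cl2, 0 °C) should give the 2-O-SEM vinylogous ester F9. LiTMP (THF, −78 °C), guided to C1–H by the acetal oxygens (alkoxymethyl-directed lithiation), gives the bridgehead organolithium F10. Acylation with 23 gives the 1-acyl 2-O-SEM compound F11. TBAF (THF, 50 °C) then removes the SEM and silyl ether groups in one operation to give 27, which also avoids the hot chloride step.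

Further compounds
F1 | step 12 | (1R,5S,7R)-4-hydroxy-8,8-dimethyl-5,7-bis(3-methylbut-2-en-1-yl)bicyclo[3.3.1]non-3-ene-2,9-dione | O=C1C=C(O)[C@]2(CC=C(C)C)C[C@@H](CC=C(C)C)C(C)(C)[C@H]1C2=O
F2 | step 12 | (1R,5S,7R)-4-hydroxy-8,8-dimethyl-5,7-bis(3-methylbut-2-en-1-yl)-3-(3-oxobutyl)bicyclo[3.3.1]non-3-ene-2,9-dione | O=C1C(CCC(C)=O)=C(O)[C@]2(CC=C(C)C)C[C@@H](CC=C(C)C)C(C)(C)[C@H]1C2=O
F3 | step 12 | (1R,5S,7R)-4-hydroxy-3-(3-hydroxy-3-methylbutyl)-8,8-dimethyl-5,7-bis(3-methylbut-2-en-1-yl)bicyclo[3.3.1]non-3-ene-2,9-dione | O=C1C(CCC(C)(C)O)=C(O)[C@]2(CC=C(C)C)C[C@@H](CC=C(C)C)C(C)(C)[C@H]1C2=O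
F4 | step 12 | 4-O-silyl enol ether of 20 (bis-TBS compound) | O=C1C(CCC(C)(C)O[Si](C)(C)C(C)(C)C)=C(O[Si](C)(C)C(C)(C)C)[C@]2(CC=C(C)C)C[C@@H](CC=C(C)C)C(C)(C)[C@H]1C2=O
F5 | step 15 | C-1 bridgehead iodide of 21 | I[C@]12C(=O)C(CCC(C)(C)O[Si](C)(C)C(C)(C)C)=C(OC)[C@](CC=C(C)C)(C[C@@H](CC=C(C)C)C1(C)C)C2=O
F6 | step 15 | C-1 bridgehead chloromagnesium derivative of 21 | Cl[Mg][C@]12C(=O)C(CCC(C)(C)O[Si](C)(C)C(C)(C)C)=C(OC)[C@](CC=C(C)C)(C[C@@H](CC=C(C)C)C1(C)C)C2=O
F7 | step 15 | (2R)-2-methylbutanal | CC[C@@H](C)C=O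
F8 | step 15 | C-1 [(2R)-1-hydroxy-2-methylbutyl] derivative of 21 (carbinol epimers) | CC[C@@H](C)C(O)[C@]12C(=O)C(CCC(C)(C)O[Si](C)(C)C(C)(C)C)=C(OC)[C@](CC=C(C)C)(C[C@@H](CC=C(C)C)C1(C)C)C2=O
F9 | step 13 | 2-O-[2-(trimethylsilyl)ethoxymethyl] enol ether of 20 (C4 ketone) | C[Si](C)(C)CCOCOC1=C(CCC(C)(C)O[Si](C)(C)C(C)(C)C)C(=O)[C@]2(CC=C(C)C)C[C@@H](CC=C(C)C)C(C)(C)[C@H]1C2=O
F10 | step 13 | C-1 bridgehead lithio derivative of F9 | C[Si](C)(C)CCOCOC1=C(CCC(C)(C)O[Si](C)(C)C(C)(C)C)C(=O)[C@]2(CC=C(C)C)C[C@@H](CC=C(C)C)C(C)(C)[C@@]1([Li])C2=O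
F11 | step 13 | C-1 [(2R)-2-methylbutanoyl] derivative of F9 | C[Si](C)(C)CCOCOC1=C(CCC(C)(C)O[Si](C)(C)C(C)(C)C)C(=O)[C@]2(CC=C(C)C)C[C@@H](CC=C(C)C)C(C)(C)[C@@]1(C(=O)[C@H](C)CC)C2=O
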